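**Retrosynthetic overview**
- Last disconnection: the C6–OMe bond. The target comes from the mirror-symmetric 3,5-diprenyl acylphloroglucinol by oxidative dearomatisation with methanol as the nucleophile; this one event installs the OMe group and the only stereocentre.
- The two aryl–prenyl bonds are cut to prenyl bromide (prenyltransferase-like C-alkylation of the phloroglucinol).
- The carbocycle is cut at the bond between the acyl-bearing carbon and a ring carbonyl (C6–C1 of the chain) to an open-chain tetraketide ester; the forward step is a chalcone-synthase-type Claisen closure, run as one cascade with the double prenylation.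
- The tetraketide is cut at C6–C7 to a triketide ester (used as its trianion) and the dihydrocinnamate starter unit.
- Ring order: the phenyl ring is bought with the starter unit; the six-membered carbocycle is the only ring formed (step 2) and is dearomatised last (step 3).

Assumption: the drawn enol tautomer is (6S), and all enol tautomers of the β-triketone count as one compound; the (R,R)-iodane of step 3 is taken to give (6S) by analogy only, to be checked by ECD on the first batch, the (S,S)-iodane giving the mirror image.

Reagent note: (R,R)-ArI(OAc)2 in step 3 is diacetoxy{2,6-bis[(1R)-1-(mesitylcarbamoyl)ethoxy]phenyl}-λ3-iodane, made beforehand from the aryl iodide (NaBO3·4H2O, AcOH) and recovered as the aryl iodide.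

**Step 1**
Reactants: 1 methyl 3,5-dioxohexanoate (2.0 equiv); 2 methyl 3-phenylpropanoate (1.0 equiv)
Product: 3 methyl 3,5,7-trioxo-9-phenylnonanoate
Conditions: LiN(iPr)2 (6.2 equiv), THF, 0 °C, 1 h; then 2, −78 → 0 °C, 2 h; then cold 1 M HCl
Reagents that add atoms: none
Why: Claisen acylation of a polyanion (Harris-type chain extension): the last-formed terminal C6 carbanion of trilithiated 1 is its most nucleophilic site and attacks the ester of 2, and the product is shielded as its polyenolate, which uses the second equivalent of trianion as base; no stereocentre is formed.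

**Step 2**
Reactants: 3 methyl 3,5,7-trioxo-9-phenylnonanoate; 4 1-bromo-3-methylbut-2-ene (prenyl bromide, 2.2 equiv)
Product: 6 1-[2,4,6-trihydroxy-3,5-bis(3-methylbut-2-en-1-yl)phenyl]-3-phenylpropan-1-one, via 2′,4′,6′-trihydroxydihydrochalcone 5 (not isolated)
Conditions: degassed 2 M aq. KOH (6 equiv), argon, 0 °C → rt, 3 h; then 0 °C, 4 added over 1 h, 2 h; then 2 M HCl to pH 2
Reagents that add atoms: none
Why: Chalcone-synthase-type Claisen (Dieckmann) condensation followed by phenolate C-alkylation: in strong aqueous KOH both 1,3-diketone units of 3 are enolised and the ester is the only electrophilic carbonyl, so C6 acylates C1 (the competing C2-to-C7 aldol to a resorcylate needs a free ketone and weaker base), the trione aromatises to 5, and its polyanion is C-alkylated twice by SN2 reaction with prenyl bromide at the two free ring carbons, water favouring C- over O-alkylation; no stereocentre is formed.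

**Step 3**
Reactants: 6 1-[2,4,6-trihydroxy-3,5-bis(3-methylbut-2-en-1-yl)phenyl]-3-phenylpropan-1-one
Product: 7 (6S)-3,5-dihydroxy-6-methoxy-4,6-bis(3-methylbut-2-en-1-yl)-2-(3-phenylpropanoyl)cyclohexa-2,4-dien-1-one (target)
Conditions: (R,R)-ArI(OAc)2 (1.05 equiv), CH2Cl2/MeOH 4:1, argon, −40 °C, 4 h
Reagents that add atoms: methanol (CO)
Why: Proposed new method: the free 4-OH of symmetric 6 exchanges for acetate on trivalent iodine and methanol attacks an ortho, prenyl-bearing carbon as the aryl iodide leaves (associative oxidative dearomatisation), the hydrogen-bonded lactamide arms of the C2-symmetric iodane blocking one of the two enantiotopic ortho carbon/face combinations so that the (6S) quaternary centre is set in the C–O bond-forming event, after which the methoxy-dienone relaxes to the enolised β-triketone 7, which cannot re-aromatise or epimerise; the closest known reactions are the PhI(OAc)2/MeOH conversion of 2-alkylphenols into 6-alkyl-6-methoxycyclohexa-2,4-dienones and the enantioselective Kita-type dearomatisations of phenols with this class of chiral aryl-λ3-iodanes, and the iodane is preformed so that no peracid meets the prenyl alkenes.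

**Compound list**
1 | methyl 3,5-dioxohexanoate | CC(=O)CC(=O)CC(=O)OC | starting material
2 | methyl 3-phenylpropanoate | COC(=O)CCc1ccccc1 | starting material
3 | methyl 3,5,7-trioxo-9-phenylnonanoate (open-chain tetraketide ester, enol mixture) | COC(=O)CC(=O)CC(=O)CC(=O)CCc1ccccc1 | intermediate
4 | 1-bromo-3-methylbut-2-ene (prenyl bromide) | CC(C)=CCBr | starting material
5 | 1-(2,4,6-trihydroxyphenyl)-3-phenylpropan-1-one (2′,4′,6′-trihydroxydihydrochalcone) | O=C(CCc1ccccc1)c1c(O)cc(O)cc1O | intermediate
6 | 1-[2,4,6-trihydroxy-3,5-bis(3-methylbut-2-en-1-yl)phenyl]-3-phenylpropan-1-one | CC(C)=CCc1c(O)c(CC=C(C)C)c(O)c(C(=O)CCc2ccccc2)c1O | intermediate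
7 | (6S)-3,5-dihydroxy-6-methoxy-4,6-bis(3-methylbut-2-en-1-yl)-2-(3-phenylpropanoyl)cyclohexa-2,4-dien-1-one | CO[C@]1(CC=C(C)C)C(=O)C(C(=O)CCc2ccccc2)=C(O)C(CC=C(C)C)=C1O | target

**Totals**
Total step count: 3. Longest linear sequence: 3 steps (1 or 2 → 3 → 6 → 7).

**Steps most likely to fail, with fallbacks**

Step 3 is the riskiest: intermolecular enantioselective methoxylation by a chiral iodane has no direct precedent, so the ee, the sense of induction and the competition from attack at the acyl-bearing carbon or over-oxidation are all open. Fallback: setting out from 6, oxidation with achiral PhI(OAc)2 (1.0 equiv) in MeOH at 0 °C gives racemic 3,5-dihydroxy-6-methoxy-4,6-bis(3-methylbut-2-en-1-yl)-2-(3-phenylpropanoyl)cyclohexa-2,4-dien-1-one F1. The enantiomers are then separated by preparative SFC on an amylose tris(3,5-dimethylphenylcarbamate) phase (CO2/MeOH with 0.1% HCO2H). The (6S) enantiomer, assigned by ECD, is 7, where the fallback rejoins the route.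

Step 2 is next: the ester may hydrolyse and divert to the aldol (resorcylic acid) mode, and prenylation in the same pot can give mono-, tri- and O-prenylated material. Fallback: setting out from 3, the ring closure is run alone (2 M aq. KOH, then acidification) and 5 is isolated and purified. The prenyl groups are then introduced by Lewis-acid Friedel–Crafts alkylation instead of phenolate alkylation, using 2-methylbut-3-en-2-ol F2 (2.2 equiv) and BF3·OEt2 in dioxane at rt, through the dimethylallyl cation. This rejoins the route at 6.

Step 1 is third: the strongly basic trianion may enolise ester 2 instead of attacking it, giving low conversion. Fallback: setting out from 2, the triketide is used in masked form. Triacetic acid lactone F3 is dilithiated (LiN(iPr)2, 2.2 equiv, THF, −78 °C) and acylated at its 6-methyl carbanion by 2 to give 4-hydroxy-6-(2-oxo-4-phenylbutyl)-2H-pyran-2-one F4. Mg(OMe)2 in MeOH at reflux then opens the pyrone, as in the methanolysis of dehydroacetic acid, to the magnesium chelate of the triketo ester, which cold dilute HCl frees. This rejoins the route at 3.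

**Further compounds**
F1 | step 3 | racemic 3,5-dihydroxy-6-methoxy-4,6-bis(3-methylbut-2-en-1-yl)-2-(3-phenylpropanoyl)cyclohexa-2,4-dien-1-one | COC1(CC=C(C)C)C(=O)C(C(=O)CCc2ccccc2)=C(O)C(CC=C(C)C)=C1O
F2 | step 2 | 2-methylbut-3-en-2-ol (bought) | CC(C)(O)C=C
F3 | step 1 | 4-hydroxy-6-methyl-2H-pyran-2-one (triacetic acid lactone, bought) | CC1=CC(O)=CC(=O)O1
F4 | step 1 | 4-hydroxy-6-(2-oxo-4-phenylbutyl)-2H-pyran-2-one | O=C(CCc1ccccc1)CC1=CC(O)=CC(=O)O1
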